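If you want the target at the end of this flask, start from its steps and charges.

    substrate + target → side product (k1 = 2.4 M⁻¹ s⁻¹)
    2 free catalyst → spent catalyst (k2 = 95 M⁻¹ s⁻¹)
    gas phase ⇌ dissolved gas, rate k3*(csat - [dissolved gas]) (k3 = 0.26 s⁻¹, csat = 2.7 mM)
    substrate + dissolved gas + free catalyst → free catalyst + target (k4 = 81000 M⁻² s⁻¹)

substrate 47 mM; gas phase 2.7 mM (held); free catalyst 0.47 mM; time 50 s

* the target standing at 50 s, as a percentage of the substrate charged
* the change that raises the amount of target at 50 s, in percent of the substrate charged most ("none" if none brings more than 2 percentage points) (delta / epsilon / zeta / none)
* amount of target at 50 s, in percent of the substrate charged, after epsilon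

- delta: doubling the saturation concentration of gas phase, all else as stated
- epsilon: doubling the transfer coefficient of step 3, all else as stated
- zeta: doubling the amount of free catalyst, all else as stated

- percent here means substrate units held: one side product counts as two
- where a step has two of a species, its rate is k times that concentration squared, and two are used at each turn
- at the start none of the gas is dissolved
- run time (flask): 50 s

- Two extreme flasks come first. If target were never eaten, it could reach what gas transfer delivers, 74.7 %.
- In the other extreme, eating is quick. Target's half-life against the charged substrate (pseudo-first-order) is 6.1 s, short against 50 s.
- Dissolved gas lasts 0.39 s, shorter than the transfer time of 3.85 s. So each gas unit arriving becomes target at once, and the start gives 13.2 %.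
- That figure is the standing level: the target at which eating matches the gas supply caught by the catalyst, in percent of the substrate charged.
- I expect the real flask near this level, and I compute only the correction. By its own step, free catalyst keeps 18.3 % of its charge at 50 s.
- I guess substrate at half its charge. Catalyst then catches 38.6 % of the gas, and my level becomes 10.2 %.
- Delta lifts my level to 20.4 %, and epsilon to 12.7 %. Zeta moves the final free catalyst from 0.0860 mM to 0.0947 mM. So I choose delta.
- The forecast, which stands above me on epsilon, says 12 %, delta and 17.3 %, since “the target is steadily eaten by the large excess of substrate”.
- The simulation gives 11.3 % and delta, with gains of 14 percentage points for delta, 5.6 points for epsilon and 1.1 points for zeta. After epsilon it gives 16.9 %.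
- This flask is not at rest at 50 s. Counting the gas that step 4 takes, its readings put the standing level at 11.5 %, below the starting 13.2 %, and target stands almost on it.
- The same flask read at 20 s has, by the same count, a level of 11.6 % and holds 9.58 %, less than that level.
- Substrate still stands at 32 % at 50 s. By 500 s side product has gained 34 points and target has lost 2.8 points, leaving 8.52 %.

(All constants were drawn at random within sensible limits; the rest is arithmetic.)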